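Slowness is the trouble: Monday's flask, with 4 mM of spent carrier, still held 18.2% of its starting material at 2.50 h. The decision for the next run is therefore how much carrier to charge.

| flask | starting material | salt in the second phase | spent carrier | remark | time | volume of the second phase over the first |
|---|---|---|---|---|---|---|
| Monday's | 2.2 M | 4.5 M | 4 mM | run made earlier |  |  |
| ash | 1.5 M | 4.50 M | 4.0 mM |  | 4.0 h | 2.0 |
| larch | 1.5 M | 4.50 M | 8.0 mM |  | 4.0 h | 2.0 |
| birch | 1.5 M | 4.50 M | 15 mM |  | 4.0 h | 2.0 |
| oak | 1.5 M | 4.50 M | 30 mM |  | 4.0 h | 2.0 |

Monday's run (percent of the starting material charged)

| time / h | target / % | starting material / % |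
|---|---|---|
| 0.333 | 17.8 | 80.7 |
| 0.833 | 38.0 | 57.5 |
| 1.50 | 54.4 | 35.6 |
| 2.50 | 66.8 | 18.2 |

(readings scatter by 0.5 percentage points)

- a species is counted by the starting material in it: one side product counts as two
- in the second phase: salt in the second phase, spent salt in the second phase; everything else is in the first
- charges count per volume of the first phase; a concentration in a rate is the amount of a species over the volume of its own phase; every rate counts per litre of the first phase
- reactions considered so far: fresh carrier -> spent catalyst A; spent carrier + salt in the second phase <-> fresh carrier + spent salt in the second phase; starting material + fresh carrier -> target + spent carrier; fresh carrier -> spent catalyst B; starting material + target -> side product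
- the earlier runs hold the two phases in the same ratio of volumes as the flask asked about
- "hardly changes" means that all values lie within two and a half points (for a concentration: within two and a half percent of the largest)

* amount of target at the end, in percent of the starting material charged for ash, larch, birch, oak, in this order
* how the row runs (falls, then rises / falls all the way / rises, then falls / hardly changes / rises all the way)

1. We replace Monday's curve of starting material by one mean falling rate, the natural log of the first reading over the last, divided by the hours between them, which reads 0.687 h⁻¹; the first stretch alone reads 0.678 h⁻¹ and the last 0.671 h⁻¹, so inside the readings the mean costs us little.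

2. Monday's run had one carrier level and stopped before 4.0 h, so we assume, untested, that the rate goes with the carrier charged and lasts to the end, and we read 0.687 mM⁻¹ as the fall per carrier, the natural log of the charge over the starting material left at the end, per unit of carrier charged.

3. By this reckoning ash keeps 6.40% of its charge and larch 0.409%, about what one reading scatters (0.5 percentage points), so we would charge the larch level at the least; the reckoning counts starting material left and not side product, so it gives us no ground for stopping there, and we would run the higher levels too. Taking off Monday's unaccounted 15.0%, we put ash's target near 78.6%. Larch's half-time of 0.504 h is shorter than ash's 1.01 h, so we expect the row to rise.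

4. The forecast gives 79%, 90.5%, 95% and 97%, a row that rises all the way, on the ground that “Faster carrier turnover outruns the bimolecular side reaction”.

The flasks give 76.5%, 93.8%, 98.2% and 99.2%: the row rises all the way.

    fresh carrier → spent catalyst A (k = 8.40 × 10⁻⁷ s⁻¹)
    spent carrier + salt in the second phase ⇌ fresh carrier + spent salt in the second phase (K = 4.90, k = 0.0430 M⁻¹ s⁻¹)
    starting material + fresh carrier → target + spent carrier (k = 1.80 M⁻¹ s⁻¹)
    fresh carrier → spent catalyst B (k = 0.00370 s⁻¹)
    starting material + target → side product (k = 2.20 × 10⁻⁵ M⁻¹ s⁻¹)

Ash ended with 11% of its starting material, not our 6.40%, having stood at 16.3% at 2.00 h, because fresh carrier goes over to spent catalyst B: without that step ash gives 94.8% of target instead of 76.5%. Read on ash, the fall per carrier is 0.562 mM⁻¹, less than our 0.687 mM⁻¹. Carried to larch, that reading leaves 1.12%, and larch holds 1.36%.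

The numbers in the tables are calculated from invented constants; noise was put on by code.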